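**Plan**

- Retrosynthesis: the acetate C–O bond is cut first, and the carbon of that CH2O arm is traced back to the carbonyl of a benzofuran-2(3H)-one. The bond between the fully substituted carbinol carbon and the ring carbon ortho to the phenolic OH (para to the CH2O-bearing ring carbon) is cut next. The angelate and 2-methylbutanoate C–O bonds lead back to a bromopyruvate and 3-hydroxybenzyl alcohol.
- Forward: a phenol ester (one step) and a chiral α-keto ester (two steps), which already carry two of the three acyl groups, are joined at the quaternary carbon by a titanium-phenoxide-templated ortho-hydroxyalkylation.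
- Enabling feature: the free phenolic OH sits on the ring carbon next to the one that bonds. Its oxygen binds titanium and delivers the ketone to that ortho carbon; the other ortho carbon is flanked by OH and CH2O. The CH2OAc carbon is carried at the ester oxidation level, so the carbinol carbon arrives as the ketone of a chelating 1,2-dicarbonyl.
- After the union the phenol closes onto the auxiliary ester to a temporary five-membered lactone. This expels the auxiliary and makes that carbon an aryl ester, which borohydride reduces beside the two alkyl esters. Lipase acetylation of the new primary OH ends the route.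
- Stereochemistry: the 2-methylbutanoate centre is bought as the (R)-acid and is never activated as an acyl electrophile. The carbinol centre is set in the key step by a (+)-8-phenylmenthyl ester. The Z-alkene comes from angelic acid, introduced as a carboxylate nucleophile.

Key step: step 4

Remark: (R)-2-methylbutanoic acid and (+)-8-phenylmenthol are taken as purchasable, and the sense of induction in step 4 is taken from the chelated s-cis face-shielding model of 8-phenylmenthyl α-keto esters.

**Route**

Step 1
Reactants: 1 3-(hydroxymethyl)phenol; 2 (R)-2-methylbutanoic acid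
Product: 3 3-hydroxybenzyl (2R)-2-methylbutanoate
Conditions: PPh3, DIAD, THF, 0 °C → rt
Reagents that add atoms: none
Why: Mitsunobu esterification should be selective for the benzylic OH because the carboxylic acid, far more acidic than the phenol, is the only effective pronucleophile, and the acid's α-stereocentre is safe because the acid reacts as a carboxylate and is never an activated acyl species.

Step 2
Reactants: 4 bromopyruvic acid; 5 (+)-8-phenylmenthol [(1S,2R,5S)-5-methyl-2-(2-phenylpropan-2-yl)cyclohexan-1-ol]
Product: 7 (1S,2R,5S)-5-methyl-2-(2-phenylpropan-2-yl)cyclohexyl 3-bromo-2-oxopropanoate, via 3-bromo-2-oxopropanoyl chloride 6 (not isolated)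
Conditions: Cl2CHOMe, 50 °C; concentrate; then 5, CH2Cl2, 0 °C → rt, N2 sweep, no amine base
Reagents that add atoms: none
Why: Dichloromethyl methyl ether converts α-keto acids into their acid chlorides without touching the bromomethyl ketone, and the very electrophilic α-keto acid chloride should acylate the hindered secondary alcohol without a base that could alkylate at CH2Br.

Step 3
Reactants: 7 (+)-8-phenylmenthyl 3-bromo-2-oxopropanoate; 8 angelic acid [(Z)-2-methylbut-2-enoic acid]
Product: 9 (1S,2R,5S)-5-methyl-2-(2-phenylpropan-2-yl)cyclohexyl 3-{[(Z)-2-methylbut-2-enoyl]oxy}-2-oxopropanoate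
Conditions: KHCO3, DMF, 0 °C → rt; dried azeotropically (toluene)
Reagents that add atoms: none
Why: SN2 displacement of the activated α-bromoketone by potassium angelate installs the angelate through its carboxylate oxygen, so no activated angeloyl species forms and Z→E isomerisation to the tiglate should not occur.

Step 4
Reactants: 3 3-hydroxybenzyl (2R)-2-methylbutanoate; 9 (+)-8-phenylmenthyl 3-(angeloyloxy)-2-oxopropanoate
Product: 11 (1S,2R,5S)-5-methyl-2-(2-phenylpropan-2-yl)cyclohexyl (2S)-2-hydroxy-2-[2-hydroxy-4-({[(2R)-2-methylbutanoyl]oxy}methyl)phenyl]-3-{[(Z)-2-methylbut-2-enoyl]oxy}propanoate, via aryloxytitanium trichloride 10 (not isolated)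
Conditions: 3, TiCl4 (1.1 equiv), CH2Cl2, 0 °C → rt, N2 sweep; then 9, −40 → −20 °C; aq. NH4Cl; chromatography
Reagents that add atoms: none
Why: Phenol 3 and TiCl4 give the aryloxytitanium trichloride 10, whose titanium is chelated by the two carbonyl oxygens of the 1,2-dicarbonyl unit of 9, so that the ketone carbon is passed within the coordination sphere, through a six-membered cyclic transition state (Ti–O–C(ipso)=C(ortho)···C=O), to the ring carbon ortho to the phenoxide oxygen, after which proton loss restores the arene. The closest known reaction type is the metal-phenoxide-templated, ortho-specific Friedel–Crafts hydroxyalkylation of phenols with chiral pyruvate and glyoxylate esters. No ring is closed. The one new stereocentre, the fully substituted carbinol carbon, is controlled by the auxiliary: the phenyl ring of the (+)-8-phenylmenthyl group stacks over the si face of the chelated s-cis keto ester, so the arene should add to the re face and give the (S)-hydroxy ester, which has the spatial arrangement of the (R)-carbinol of the target. The step needs ortho rather than para attack, which the O–Ti tether secures, and attack at the ortho carbon that is para to the CH2O-bearing carbon rather than at the one flanked by OH and CH2O, which sterics secure. The benzylic ester should survive because its CH2 is meta to the phenoxide oxygen and cannot ionise with its help, and any minor diastereomer can be removed here because the auxiliary is still attached.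

Step 5
Reactants: 11 (+)-8-phenylmenthyl (2S)-hydroxy ester adduct
Product: 12 [(3S)-3-hydroxy-3-({[(Z)-2-methylbut-2-enoyl]oxy}methyl)-2-oxo-2,3-dihydro-1-benzofuran-6-yl]methyl (2R)-2-methylbutanoate
Conditions: CSA (0.2 equiv), toluene, 70 °C
Reagents that add atoms: none
Why: Acid-catalysed intramolecular transesterification (5-exo-trig lactonisation) of the ortho phenol onto the α-hydroxy ester should be driven by the gem-disubstituted carbon and by release of the bulky auxiliary alcohol, and it does not touch the stereocentre.

Step 6
Reactants: 12 (3S)-benzofuranone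
Product: 13 (2R)-2,3-dihydroxy-2-[2-hydroxy-4-({[(2R)-2-methylbutanoyl]oxy}methyl)phenyl]propyl (Z)-2-methylbut-2-enoate
Conditions: NaBH4, THF–EtOH, −20 → 0 °C; pH 7 buffer quench
Reagents that add atoms: none
Why: Borohydride reduces an aryl ester (here also α-hydroxy-activated) much faster than alkyl or conjugated esters, so the lactone should open through the lactol and hydroxy aldehyde to the primary alcohol and free the phenol while the angelate, the benzylic ester and the quaternary centre stay intact.

Step 7
Reactants: 13 (2R)-diol monoangelate
Product: 14 (2R)-3-acetoxy-2-hydroxy-2-[2-hydroxy-4-({[(2R)-2-methylbutanoyl]oxy}methyl)phenyl]propyl (Z)-2-methylbut-2-enoate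
Conditions: immobilised Burkholderia cepacia lipase, vinyl acetate, MTBE, 30 °C
Reagents that add atoms: vinyl acetate, CC(=O)OC=C
Why: Lipase-catalysed irreversible transesterification with an enol ester acylates primary aliphatic hydroxyls but not phenols or tertiary alcohols, and the neutral medium should prevent acyl migration between the two CH2O arms.

**Compound list**

1 | 3-(hydroxymethyl)phenol | OCc1cccc(O)c1 | starting material
2 | (R)-2-methylbutanoic acid | CC[C@@H](C)C(=O)O | starting material
3 | 3-hydroxybenzyl (2R)-2-methylbutanoate | CC[C@@H](C)C(=O)OCc1cccc(O)c1 | intermediate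
4 | bromopyruvic acid (3-bromo-2-oxopropanoic acid) | O=C(O)C(=O)CBr | starting material
5 | (+)-8-phenylmenthol, (1S,2R,5S)-5-methyl-2-(2-phenylpropan-2-yl)cyclohexan-1-ol | O[C@H]1C[C@@H](C)CC[C@@H]1C(C)(C)c1ccccc1 | starting material
6 | 3-bromo-2-oxopropanoyl chloride | O=C(Cl)C(=O)CBr | intermediate
7 | (1S,2R,5S)-5-methyl-2-(2-phenylpropan-2-yl)cyclohexyl 3-bromo-2-oxopropanoate | O=C(CBr)C(=O)O[C@H]1C[C@@H](C)CC[C@@H]1C(C)(C)c1ccccc1 | intermediate
8 | angelic acid, (Z)-2-methylbut-2-enoic acid | C/C=C(/C)C(=O)O | starting material
9 | (1S,2R,5S)-5-methyl-2-(2-phenylpropan-2-yl)cyclohexyl 3-{[(Z)-2-methylbut-2-enoyl]oxy}-2-oxopropanoate | C/C=C(/C)C(=O)OCC(=O)C(=O)O[C@H]1C[C@@H](C)CC[C@@H]1C(C)(C)c1ccccc1 | intermediate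
10 | trichloro{3-[({(2R)-2-methylbutanoyl}oxy)methyl]phenoxy}titanium | CC[C@@H](C)C(=O)OCc1cccc(O[Ti](Cl)(Cl)Cl)c1 | intermediate
11 | (+)-8-phenylmenthyl (2S)-2-hydroxy-2-[2-hydroxy-4-({[(2R)-2-methylbutanoyl]oxy}methyl)phenyl]-3-{[(Z)-2-methylbut-2-enoyl]oxy}propanoate | C/C=C(/C)C(=O)OC[C@](O)(C(=O)O[C@H]1C[C@@H](C)CC[C@@H]1C(C)(C)c1ccccc1)c1ccc(COC(=O)[C@H](C)CC)cc1O | intermediate
12 | [(3S)-3-hydroxy-3-({[(Z)-2-methylbut-2-enoyl]oxy}methyl)-2-oxo-2,3-dihydro-1-benzofuran-6-yl]methyl (2R)-2-methylbutanoate | C/C=C(/C)C(=O)OC[C@]1(O)C(=O)Oc2cc(COC(=O)[C@H](C)CC)ccc12 | intermediate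
13 | (2R)-2,3-dihydroxy-2-[2-hydroxy-4-({[(2R)-2-methylbutanoyl]oxy}methyl)phenyl]propyl (Z)-2-methylbut-2-enoate | C/C=C(/C)C(=O)OC[C@](O)(CO)c1ccc(COC(=O)[C@H](C)CC)cc1O | intermediate
14 | (2R)-3-acetoxy-2-hydroxy-2-[2-hydroxy-4-({[(2R)-2-methylbutanoyl]oxy}methyl)phenyl]propyl (Z)-2-methylbut-2-enoate | C/C=C(/C)C(=O)OC[C@](O)(COC(C)=O)c1ccc(COC(=O)[C@H](C)CC)cc1O | target

**Summary**

Total step count: 7. Longest linear sequence: 6 steps (steps 2–7).

**Steps most likely to fail, with fallbacks**

Step 4. The auxiliary may discriminate the two ketone faces incompletely, or its sense may reverse with the metal, and the keto ester may enolise under the Lewis acid. The fallback replaces auxiliary control by catalyst control; it sets out from 3 and 8 and returns at 12. Angelic acid 8 is alkylated with commercial ethyl bromopyruvate (KHCO3, DMF) to ethyl 3-{[(Z)-2-methylbut-2-enoyl]oxy}-2-oxopropanoate F1. Phenol 3 and F1 are then combined under a bifunctional cinchona squaramide in toluene at 0 °C, a hydrogen-bond-templated enantioselective ortho-Friedel–Crafts hydroxyalkylation of the known phenol/α-keto ester type. Of the quinine- and quinidine-derived catalysts, the one that delivers the (S)-adduct is kept. This should give ethyl (2S)-2-hydroxy-2-[2-hydroxy-4-({[(2R)-2-methylbutanoyl]oxy}methyl)phenyl]-3-{[(Z)-2-methylbut-2-enoyl]oxy}propanoate F2, which closes under catalytic CSA with loss of ethanol to lactone 12.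

Step 6. Under the basic borohydride conditions the angeloyl group may migrate from its CH2O arm to the new alkoxide on the other arm. This exchange of the two arms inverts the carbinol centre and would erode enantiopurity; slow attack on the two alkyl esters is a second concern. The fallback sets out from 12 and returns at 13, splitting the reduction into two stages that never place a free alkoxide next to the angelate. DIBAL-H (toluene, −78 °C) should take the activated aryl lactone only to the aluminium-bound lactol, isolated after Rochelle-salt work-up as [(3S)-2,3-dihydroxy-3-({[(Z)-2-methylbut-2-enoyl]oxy}methyl)-2,3-dihydro-1-benzofuran-6-yl]methyl (2R)-2-methylbutanoate F3. The open hydroxy-aldehyde form of F3 is then reduced under acidic conditions with NaBH(OAc)3 in AcOH–MeCN at 0 °C (hydroxyl-directed acyloxyborohydride reduction) to 13.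

Step 7. Turnover may be slow or absent because the neopentylic hydroxyl next to the quaternary centre fits the enzyme's acceptor site poorly. The fallback sets out from 13 and returns at 14 by acetylating twice and removing one acetyl chemoselectively. Ac2O, pyridine and catalytic DMAP at 0 °C should acetylate the primary OH and the phenol but not the tertiary OH, giving (2R)-3-acetoxy-2-[2-acetoxy-4-({[(2R)-2-methylbutanoyl]oxy}methyl)phenyl]-2-hydroxypropyl (Z)-2-methylbut-2-enoate F4. The aryl acetate of F4 is then cleaved selectively with NH4OAc in aqueous MeOH at rt, where aryl esters react far faster than alkyl esters, to give 14.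

**Further compounds**

F1 | step 4 | ethyl 3-{[(Z)-2-methylbut-2-enoyl]oxy}-2-oxopropanoate | C/C=C(/C)C(=O)OCC(=O)C(=O)OCC
F2 | step 4 | ethyl (2S)-2-hydroxy-2-[2-hydroxy-4-({[(2R)-2-methylbutanoyl]oxy}methyl)phenyl]-3-{[(Z)-2-methylbut-2-enoyl]oxy}propanoate | C/C=C(/C)C(=O)OC[C@](O)(C(=O)OCC)c1ccc(COC(=O)[C@H](C)CC)cc1O
F3 | step 6 | [(3S)-2,3-dihydroxy-3-({[(Z)-2-methylbut-2-enoyl]oxy}methyl)-2,3-dihydro-1-benzofuran-6-yl]methyl (2R)-2-methylbutanoate | C/C=C(/C)C(=O)OC[C@]1(O)C(O)Oc2cc(COC(=O)[C@H](C)CC)ccc12
F4 | step 7 | (2R)-3-acetoxy-2-[2-acetoxy-4-({[(2R)-2-methylbutanoyl]oxy}methyl)phenyl]-2-hydroxypropyl (Z)-2-methylbut-2-enoate | C/C=C(/C)C(=O)OC[C@](O)(COC(C)=O)c1ccc(COC(=O)[C@H](C)CC)cc1OC(C)=O
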